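**Retrosynthetic overview**

- Locants are those of spiro[5.5]undecane: C6 is the spiro carbon, ring B = C6–C1H2–C2HBr–C3(Me)Cl–C4H2–C5H2, ring A = C6–C7(=CH2)–C8H2–C9H(OH)–C10HBr–C11Me2. The strategy rests on ring B: its heteroatom-bearing C3 lies para to the quaternary C6, so ring B is a disguised para-alkylphenol (a cyclohexa-2,5-dienone), and C6 is a stereocentre only because C2 is not C4; the spiro carbon can therefore be built without chirality and fixed afterwards by reacting one enone arm.
- Late stage: C3–Cl from the C3 tertiary alcohol by retentive chlorination; the alcohol from MeLi addition to the C2-bromo C3-ketone; that from the C1=C2 enone by 1,4-hydrosilylation and bromination; the mono-enone from arm-selective 1,4-reduction of the symmetric spirodienone.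
- Key disconnection C6–C7: gold-catalysed 6-exo-dig ipso-cyclisation of a free phenol onto a terminal alkyne, which closes ring A and turns the arene into the dienone of ring B.
- Cyclisation precursor: C6–C11 by Friedel–Crafts alkylation of anisole with 3-methylbut-2-enoic acid; C10 by catalytic enantioselective α-bromination of the derived aldehyde; C7, C8 and the methylene carbon by allenylboronate propargylation; C9 by oxidation and hydride reduction anti to bromine.
- Ring order: ring B is bought as the benzene ring of anisole, ring A is closed second (key step), ring B is then reduced and functionalised one arm at a time.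

Key step: step 12

Assumption: the (2R,5R) enantiomer of 2,5-diphenylpyrrolidine is taken to give the (S)-α-bromo aldehyde, as the face-shielding model of its enamine predicts; should the sense prove opposite, the (2S,5S) catalyst is used and nothing else changes.

**Route**

Step 1
Reactants: 1 anisole; 2 3-methylbut-2-enoic acid
Product: 3 3-(4-methoxyphenyl)-3-methylbutanoic acid
Conditions: AlCl3 (2.5 equiv), 1 in excess, CH2Cl2, 0 °C → rt; aq. HCl work-up
Reagents that add atoms: none
Why: Friedel–Crafts alkylation, in which AlCl3 turns the β-carbon of the acrylic acid into a tertiary carbocation equivalent that attacks anisole para to the methoxy group (the ortho positions are too crowded for a tertiary electrophile), so the C6–C11 bond and the quaternary C11 are made in one operation.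

Step 2
Reactants: 3 3-(4-methoxyphenyl)-3-methylbutanoic acid
Product: 4 3-(4-hydroxyphenyl)-3-methylbutanoic acid
Conditions: BBr3 (3 equiv), CH2Cl2, −78 °C → rt; H2O
Reagents that add atoms: none
Why: Lewis-acid cleavage of an aryl methyl ether, in which BBr3 binds the methoxy oxygen and bromide removes the methyl group by SN2, the boron esters of the phenol and of the acid being hydrolysed on work-up.

Step 3
Reactants: 4 3-(4-hydroxyphenyl)-3-methylbutanoic acid
Product: 5 methyl 3-(4-hydroxyphenyl)-3-methylbutanoate
Conditions: MeOH, H2SO4 (cat.), reflux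
Reagents that add atoms: methanol, CO
Why: Fischer esterification in excess methanol, during which the para-phenol cannot lactonise onto the side chain and stays free.

Step 4
Reactants: 5 methyl 3-(4-hydroxyphenyl)-3-methylbutanoate
Product: 6 methyl 3-[4-(tert-butyldimethylsilyloxy)phenyl]-3-methylbutanoate
Conditions: TBSCl, imidazole, DMF, rt
Reagents that add atoms: tert-butyldimethylsilyl chloride, CC(C)(C)[Si](C)(C)Cl
Why: imidazole-promoted silylation of the phenol masks the acidic OH before the hydride and enamine chemistry.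

Step 5
Reactants: 6 methyl 3-[4-(tert-butyldimethylsilyloxy)phenyl]-3-methylbutanoate
Product: 7 3-[4-(tert-butyldimethylsilyloxy)phenyl]-3-methylbutanal
Conditions: i-Bu2AlH (1.05 equiv), CH2Cl2, −78 °C; MeOH, then aq. KNaC4H4O6 (sodium potassium tartrate)
Reagents that add atoms: none
Why: partial reduction of an ester, in which the tetrahedral aluminium hemiacetal is stable at −78 °C and collapses to the aldehyde only on work-up, the neopentyl-type surroundings of the ester helping the reduction to stop at this stage.

Step 6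
Reactants: 7 3-[4-(tert-butyldimethylsilyloxy)phenyl]-3-methylbutanal
Product: 8 (2S)-2-bromo-3-[4-(tert-butyldimethylsilyloxy)phenyl]-3-methylbutanal
Conditions: (2R,5R)-2,5-diphenylpyrrolidine (20 mol %), PhCO2H (20 mol %), 4,4-dibromo-2,6-di-tert-butylcyclohexa-2,5-dienone (1.1 equiv), H2O (2 equiv), CH2Cl2/pentane, −40 °C; cold silica plug, used at once
Reagents that add atoms: 4,4-dibromo-2,6-di-tert-butylcyclohexa-2,5-dienone, CC(C)(C)C1=CC(Br)(Br)C=C(C(C)(C)C)C1=O
Why: enamine-catalysed electrophilic α-bromination, in which the C2-symmetric pyrrolidine forms an E-enamine with one face covered by a phenyl group, so that electrophilic bromine from the dienone should enter from the open face and set C10 as (S); this is the only external source of chirality, and the labile bromo aldehyde is taken on without storage.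

Step 7
Reactants: 8 (2S)-2-bromo-3-[4-(tert-butyldimethylsilyloxy)phenyl]-3-methylbutanal; 9 allenylboronic acid pinacol ester (4,4,5,5-tetramethyl-2-(propa-1,2-dienyl)-1,3,2-dioxaborolane)
Product: 10 (4RS,5S)-5-bromo-6-[4-(tert-butyldimethylsilyloxy)phenyl]-6-methylhept-1-yn-4-ol (both C4 epimers)
Conditions: toluene, 4 Å MS, (PhO)2P(O)OH (5 mol %), 0 °C; pH 7 buffer
Reagents that add atoms: none
Why: propargylation of an aldehyde by an allenylboronate through a closed six-membered SE2' transition state, which gives only the homopropargylic alcohol and uses no zerovalent metal that could insert into the C–Br bond; the epimer ratio at the carbinol carbon (C9) does not matter because this carbon is oxidised next.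

Step 8
Reactants: 10 (4RS,5S)-5-bromo-6-[4-(tert-butyldimethylsilyloxy)phenyl]-6-methylhept-1-yn-4-ol
Product: 11 (5S)-5-bromo-6-[4-(tert-butyldimethylsilyloxy)phenyl]-6-methylhept-1-yn-4-one
Conditions: Dess–Martin periodinane (1.3 equiv), NaHCO3, CH2Cl2, 0 °C; cold filtration, used at once
Reagents that add atoms: none
Why: Dess–Martin oxidation under bicarbonate buffer converts the secondary alcohol into the β,γ-ynone without a base strong enough to isomerise it to the allenyl ketone or to enolise the bromine-bearing C10.

Step 9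
Reactants: 11 (5S)-5-bromo-6-[4-(tert-butyldimethylsilyloxy)phenyl]-6-methylhept-1-yn-4-one
Product: 12 (4S,5S)-5-bromo-6-[4-(tert-butyldimethylsilyloxy)phenyl]-6-methylhept-1-yn-4-ol
Conditions: LiBH(s-Bu)3 (1.1 equiv), THF, −78 °C; AcOH/THF at −78 °C, pH 7 buffer (no alkaline peroxide)
Reagents that add atoms: none
Why: non-chelating hydride reduction of an α-bromo ketone under polar Felkin–Anh control, in which the bulky borohydride adds antiperiplanar to the C–Br bond and past the small hydrogen on C10, which should give the (4S,5S) bromohydrin that becomes the trans-diequatorial C9–O/C10–Br pair of ring A (the propargylation itself would favour the other epimer, hence the oxidation–reduction detour).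

Step 10
Reactants: 12 (4S,5S)-5-bromo-6-[4-(tert-butyldimethylsilyloxy)phenyl]-6-methylhept-1-yn-4-ol
Product: 13 (4S,5S)-5-bromo-4-(tert-butyldimethylsilyloxy)-6-[4-(tert-butyldimethylsilyloxy)phenyl]-6-methylhept-1-yne
Conditions: TBSOTf, 2,6-lutidine, CH2Cl2, −78 → 0 °C
Reagents that add atoms: tert-butyldimethylsilyl trifluoromethanesulfonate, CC(C)(C)[Si](C)(C)OS(=O)(=O)C(F)(F)F
Why: silyl triflate silylation of a hindered secondary alcohol with a non-nucleophilic pyridine base that cannot close the bromohydrin to an epoxide, the bulky ether later keeping the C9 oxygen away from the gold-activated alkyne.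

Step 11
Reactants: 13 (4S,5S)-5-bromo-4-(tert-butyldimethylsilyloxy)-6-[4-(tert-butyldimethylsilyloxy)phenyl]-6-methylhept-1-yne
Product: 14 4-[(3S,4S)-3-bromo-4-(tert-butyldimethylsilyloxy)-2-methylhept-6-yn-2-yl]phenol
Conditions: KHF2 (2.5 equiv), MeOH, rt
Reagents that add atoms: none
Why: chemoselective desilylation, since bifluoride in methanol cleaves aryl silyl ethers much faster than alkyl silyl ethers and the medium is weakly acidic, so no phenoxide is formed that could expel the C10 bromide through a spiro three-membered ring (aryl participation).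

Step 12
Reactants: 14 4-[(3S,4S)-3-bromo-4-(tert-butyldimethylsilyloxy)-2-methylhept-6-yn-2-yl]phenol
Product: 15 (9S,10S)-10-bromo-9-(tert-butyldimethylsilyloxy)-11,11-dimethyl-7-methylidenespiro[5.5]undeca-1,4-dien-3-one
Conditions: Ph3PAuNTf2 (5 mol %), 4 Å MS, CH2Cl2, rt, no base
Reagents that add atoms: none
Why: Proposed new method: monovalent gold π-activates the terminal alkyne, the arene carbon para to the hydroxyl (C6) adds anti to gold at the internal alkyne carbon C7, the resulting oxocarbenium ion loses the phenol proton to give the cross-conjugated dienone, and protodeauration of the alkenylgold leaves the exocyclic methylene. The closest known reaction types are gold-catalysed dearomative ipso-cyclisations of phenols onto tethered alkynes that give spiro[4.5]decadienones and gold-catalysed 6-exo-dig carbocyclisations of the Conia-ene type; the present case joins the two on an all-carbon tether with a quaternary benzylic carbon. Ring A is closed 6-exo-dig through the C6–C7 bond, via a chair in which C9–OTBS and C10–Br are equatorial and the gem-dimethyl group at C11 favours closure (Thorpe–Ingold effect). No new stereocentre is formed: C6 becomes quaternary but stays non-stereogenic because the two dienone arms are identical, and C9 and C10 are not touched. The step needs ipso instead of ortho carbon attack, exo instead of endo closure and carbon instead of oxygen attack; these are secured by the para hydroxyl (the ortho carbons are meta to it and would give a seven-membered ring), by the Markovnikov bias of the terminal alkyne and by the bulky silyl ether on the C9 oxygen. The medium contains no base, so no phenoxide arises that could displace the C10 bromide.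

Step 13
Reactants: 15 (9S,10S)-10-bromo-9-(tert-butyldimethylsilyloxy)-11,11-dimethyl-7-methylidenespiro[5.5]undeca-1,4-dien-3-one
Product: 17 (6S,9S,10S)-10-bromo-9-(tert-butyldimethylsilyloxy)-11,11-dimethyl-7-methylidenespiro[5.5]undec-1-en-3-one, via silyl dienol ether 16 (not isolated)
Conditions: Cu(OAc)2 (5 mol %), 1,2-bis(diphenylphosphino)benzene (5 mol %), (EtO)2MeSiH (1.05 equiv), toluene, −20 °C; then 1 M HCl, THF, 0 °C
Reagents that add atoms: none
Why: 1,4-reduction of a cross-conjugated dienone by monovalent copper hydride (CuH, formed from Cu(OAc)2 and the silane), in which the first hydride is trapped as the silyl dienol ether and over-reduction is blocked; the hydride should go to the β-carbon of the arm that is axial on the ring A chair, because the equatorial arm is wedged between the exocyclic methylene (allylic 1,3-strain) and both C11 methyl groups, and this choice of arm makes C6 stereogenic with the (S) configuration.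

Step 14
Reactants: 17 (6S,9S,10S)-10-bromo-9-(tert-butyldimethylsilyloxy)-11,11-dimethyl-7-methylidenespiro[5.5]undec-1-en-3-one
Product: 18 (6S,9S,10S)-10-bromo-9-(tert-butyldimethylsilyloxy)-11,11-dimethyl-7-methylidene-3-(triethylsilyloxy)spiro[5.5]undec-2-ene
Conditions: RhCl(PPh3)3 (2 mol %), Et3SiH (1.5 equiv), THF, 50 °C; filtration through deactivated silica
Reagents that add atoms: triethylsilane, CC[SiH](CC)CC
Why: rhodium-catalysed 1,4-hydrosilylation of the remaining enone puts hydrogen on C1 and silicon on oxygen, which fixes the enol double bond at C2=C3 without regiochemical ambiguity, while the hindered 1,1-disubstituted exocyclic alkene is left alone.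

Step 15
Reactants: 18 (6S,9S,10S)-10-bromo-9-(tert-butyldimethylsilyloxy)-11,11-dimethyl-7-methylidene-3-(triethylsilyloxy)spiro[5.5]undec-2-ene
Product: 20 (2S,6S,9S,10S)-2,10-dibromo-9-(tert-butyldimethylsilyloxy)-11,11-dimethyl-7-methylidenespiro[5.5]undecan-3-one, via C2-epimeric bromoketone mixture 19 (not isolated)
Conditions: NBS (1.05 equiv), THF, −78 °C; then LiBr (3 equiv), THF, rt
Reagents that add atoms: N-bromosuccinimide, O=C1CCC(=O)N1Br
Why: electrophilic bromination of a silyl enol ether places bromine only on C2, and bromide-for-bromide SN2 exchange at this α-keto carbon then equilibrates C2 to the thermodynamic equatorial (2S) bromide, since the axial epimer is syn-diaxial to C7 on the ring B chair.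

Step 16
Reactants: 20 (2S,6S,9S,10S)-2,10-dibromo-9-(tert-butyldimethylsilyloxy)-11,11-dimethyl-7-methylidenespiro[5.5]undecan-3-one; 21 methyllithium
Product: 22 (2S,3S,6S,9S,10S)-2,10-dibromo-9-(tert-butyldimethylsilyloxy)-3,11,11-trimethyl-7-methylidenespiro[5.5]undecan-3-ol
Conditions: MeAl(OAr)2 (Ar = 2,6-di-tert-butyl-4-methylphenyl, 3 equiv), toluene, −78 °C; 21 (3 equiv, Et2O), −78 °C; AcOH/THF quench at −78 °C
Reagents that add atoms: none
Why: amphiphilic carbonyl alkylation, in which the very bulky aluminium bis(aryloxide) binds the carbonyl oxygen from the open equatorial side so that MeLi must add along the axial trajectory, which should give the axial methyl group and the equatorial tertiary alcohol trans to the C2 bromide; at −78 °C 1,2-addition should outrun enolisation and attack at bromine, and the diequatorial bromohydrin alkoxide cannot close to an epoxide.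

Step 17
Reactants: 22 (2S,3S,6S,9S,10S)-2,10-dibromo-9-(tert-butyldimethylsilyloxy)-3,11,11-trimethyl-7-methylidenespiro[5.5]undecan-3-ol
Product: 24 tert-butyldimethylsilyl ether of (2S,3S,6S,9S,10S)-2,10-dibromo-3-chloro-3,11,11-trimethyl-7-methylidenespiro[5.5]undecan-9-ol, via tertiary chlorosulfite 23 (not isolated)
Conditions: SOCl2 (1.5 equiv), CH2Cl2, −78 → −20 °C, no amine base (TiCl4, 5 mol %, if the chlorosulfite persists)
Reagents that add atoms: thionyl chloride, O=S(Cl)Cl
Why: chlorination of a tertiary alcohol by thionyl chloride with internal return (SNi), in which the chlorosulfite ionises to a tight ion pair, sulfur dioxide is lost and chloride comes back on the face the oxygen left while the vicinal C2 bromine bridges or shields the opposite face, so that C3 should be chlorinated with retention and trans to bromine; the C9 oxygen is silylated and cannot react.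

Step 18
Reactants: 24 tert-butyldimethylsilyl ether of (2S,3S,6S,9S,10S)-2,10-dibromo-3-chloro-3,11,11-trimethyl-7-methylidenespiro[5.5]undecan-9-ol
Product: 25 (2S,3S,6S,9S,10S)-2,10-dibromo-3-chloro-3,11,11-trimethyl-7-methylidenespiro[5.5]undecan-9-ol (CNP0247242.1)
Conditions: HF·pyridine, pyridine, THF, 0 °C → rt
Reagents that add atoms: none
Why: fluoride-mediated cleavage of the secondary silyl ether under buffered acidic conditions that should not touch the tertiary chloride, the two bromides or the exocyclic alkene.

**Compound list**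

1 | anisole | COc1ccccc1 | starting material
2 | 3-methylbut-2-enoic acid | CC(C)=CC(=O)O | starting material
3 | 3-(4-methoxyphenyl)-3-methylbutanoic acid | COc1ccc(cc1)C(C)(C)CC(=O)O | intermediate
4 | 3-(4-hydroxyphenyl)-3-methylbutanoic acid | OC(=O)CC(C)(C)c1ccc(O)cc1 | intermediate
5 | methyl 3-(4-hydroxyphenyl)-3-methylbutanoate | COC(=O)CC(C)(C)c1ccc(O)cc1 | intermediate
6 | methyl 3-[4-(tert-butyldimethylsilyloxy)phenyl]-3-methylbutanoate | COC(=O)CC(C)(C)c1ccc(O[Si](C)(C)C(C)(C)C)cc1 | intermediate
7 | 3-[4-(tert-butyldimethylsilyloxy)phenyl]-3-methylbutanal | CC(C)(CC=O)c1ccc(O[Si](C)(C)C(C)(C)C)cc1 | intermediate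
8 | (2S)-2-bromo-3-[4-(tert-butyldimethylsilyloxy)phenyl]-3-methylbutanal | O=C[C@@H](Br)C(C)(C)c1ccc(O[Si](C)(C)C(C)(C)C)cc1 | intermediate
9 | allenylboronic acid pinacol ester | C=C=CB1OC(C)(C)C(C)(C)O1 | starting material
10 | (4RS,5S)-5-bromo-6-[4-(tert-butyldimethylsilyloxy)phenyl]-6-methylhept-1-yn-4-ol | C#CCC(O)[C@@H](Br)C(C)(C)c1ccc(O[Si](C)(C)C(C)(C)C)cc1 | intermediate
11 | (5S)-5-bromo-6-[4-(tert-butyldimethylsilyloxy)phenyl]-6-methylhept-1-yn-4-one | C#CCC(=O)[C@@H](Br)C(C)(C)c1ccc(O[Si](C)(C)C(C)(C)C)cc1 | intermediate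
12 | (4S,5S)-5-bromo-6-[4-(tert-butyldimethylsilyloxy)phenyl]-6-methylhept-1-yn-4-ol | C#CC[C@H](O)[C@@H](Br)C(C)(C)c1ccc(O[Si](C)(C)C(C)(C)C)cc1 | intermediate
13 | (4S,5S)-5-bromo-4-(tert-butyldimethylsilyloxy)-6-[4-(tert-butyldimethylsilyloxy)phenyl]-6-methylhept-1-yne | C#CC[C@H](O[Si](C)(C)C(C)(C)C)[C@@H](Br)C(C)(C)c1ccc(O[Si](C)(C)C(C)(C)C)cc1 | intermediate
14 | 4-[(3S,4S)-3-bromo-4-(tert-butyldimethylsilyloxy)-2-methylhept-6-yn-2-yl]phenol | C#CC[C@H](O[Si](C)(C)C(C)(C)C)[C@@H](Br)C(C)(C)c1ccc(O)cc1 | intermediate
15 | (9S,10S)-10-bromo-9-(tert-butyldimethylsilyloxy)-11,11-dimethyl-7-methylidenespiro[5.5]undeca-1,4-dien-3-one | C=C1C[C@H](O[Si](C)(C)C(C)(C)C)[C@@H](Br)C(C)(C)C12C=CC(=O)C=C2 | intermediate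
16 | (6S,9S,10S)-10-bromo-9-(tert-butyldimethylsilyloxy)-3-[diethoxy(methyl)silyloxy]-11,11-dimethyl-7-methylidenespiro[5.5]undeca-1,3-diene (silyl dienol ether) | C=C1C[C@H](O[Si](C)(C)C(C)(C)C)[C@@H](Br)C(C)(C)[C@]12CC=C(O[Si](C)(OCC)OCC)C=C2 | intermediate
17 | (6S,9S,10S)-10-bromo-9-(tert-butyldimethylsilyloxy)-11,11-dimethyl-7-methylidenespiro[5.5]undec-1-en-3-one | C=C1C[C@H](O[Si](C)(C)C(C)(C)C)[C@@H](Br)C(C)(C)[C@]12CCC(=O)C=C2 | intermediate
18 | (6S,9S,10S)-10-bromo-9-(tert-butyldimethylsilyloxy)-11,11-dimethyl-7-methylidene-3-(triethylsilyloxy)spiro[5.5]undec-2-ene | C=C1C[C@H](O[Si](C)(C)C(C)(C)C)[C@@H](Br)C(C)(C)[C@]12CCC(O[Si](CC)(CC)CC)=CC2 | intermediate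
19 | (2RS,6S,9S,10S)-2,10-dibromo-9-(tert-butyldimethylsilyloxy)-11,11-dimethyl-7-methylidenespiro[5.5]undecan-3-one (C2 epimers) | C=C1C[C@H](O[Si](C)(C)C(C)(C)C)[C@@H](Br)C(C)(C)[C@]12CCC(=O)C(Br)C2 | intermediate
20 | (2S,6S,9S,10S)-2,10-dibromo-9-(tert-butyldimethylsilyloxy)-11,11-dimethyl-7-methylidenespiro[5.5]undecan-3-one | C=C1C[C@H](O[Si](C)(C)C(C)(C)C)[C@@H](Br)C(C)(C)[C@]12CCC(=O)[C@@H](Br)C2 | intermediate
21 | methyllithium | [Li]C | starting material
22 | (2S,3S,6S,9S,10S)-2,10-dibromo-9-(tert-butyldimethylsilyloxy)-3,11,11-trimethyl-7-methylidenespiro[5.5]undecan-3-ol | C=C1C[C@H](O[Si](C)(C)C(C)(C)C)[C@@H](Br)C(C)(C)[C@]12CC[C@](C)(O)[C@@H](Br)C2 | intermediate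
23 | chlorosulfite of alcohol 22 at C3 | C=C1C[C@H](O[Si](C)(C)C(C)(C)C)[C@@H](Br)C(C)(C)[C@]12CC[C@](C)(OS(=O)Cl)[C@@H](Br)C2 | intermediate
24 | tert-butyldimethylsilyl ether of (2S,3S,6S,9S,10S)-2,10-dibromo-3-chloro-3,11,11-trimethyl-7-methylidenespiro[5.5]undecan-9-ol | C=C1C[C@H](O[Si](C)(C)C(C)(C)C)[C@@H](Br)C(C)(C)[C@]12CC[C@](C)(Cl)[C@@H](Br)C2 | intermediate
25 | (2S,3S,6S,9S,10S)-2,10-dibromo-3-chloro-3,11,11-trimethyl-7-methylidenespiro[5.5]undecan-9-ol | C=C1C[C@H](O)[C@@H](Br)C(C)(C)[C@]12CC[C@](C)(Cl)[C@@H](Br)C2 | target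

**Step count and risks**

Total step count: 18. Longest linear sequence: 18 steps (anisole to 25).

Steps most likely to fail:

1. Step 12 (the labelled step). The crowded ipso carbon, flanked by the quaternary C11, may not attack the gold-activated alkyne, the alkyne may be hydrated, the catalyst may be lost by halide abstraction, or the acid-sensitive dienone may rearrange with rearomatisation. The fallback uses known chemistry, Birch reduction in place of dearomatisation and an intramolecular Mizoroki–Heck reaction in place of the gold step; it sets out from 3 and comes back at 17.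
   - Birch reduction of 3 (Li, liquid NH3, t-BuOH) should give 3-(4-methoxycyclohexa-1,4-dien-1-yl)-3-methylbutanoic acid F1.
   - Acetal exchange with ethylene glycol (PPTS) should give 3-(1,4-dioxaspiro[4.5]dec-7-en-8-yl)-3-methylbutanoic acid F2.
   - LiAlH4 should give 3-(1,4-dioxaspiro[4.5]dec-7-en-8-yl)-3-methylbutan-1-ol F3, and Parikh–Doering oxidation the aldehyde 3-(1,4-dioxaspiro[4.5]dec-7-en-8-yl)-3-methylbutanal F4.
   - The enamine bromination of step 6 should give (2S)-2-bromo-3-(1,4-dioxaspiro[4.5]dec-7-en-8-yl)-3-methylbutanal F5.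
   - Allylboration with 2-bromoallylboronic acid pinacol ester should give (4RS,5S)-2,5-dibromo-6-(1,4-dioxaspiro[4.5]dec-7-en-8-yl)-6-methylhept-1-en-4-ol F6.
   - Dess–Martin oxidation should give (5S)-2,5-dibromo-6-(1,4-dioxaspiro[4.5]dec-7-en-8-yl)-6-methylhept-1-en-4-one F7, and LiBH(s-Bu)3 as in step 9 the (4S,5S)-2,5-dibromo-6-(1,4-dioxaspiro[4.5]dec-7-en-8-yl)-6-methylhept-1-en-4-ol F8.
   - TBSOTf/2,6-lutidine should give the tert-butyldimethylsilyl ether of that alcohol F9.
   - With Pd(OAc)2, PPh3 and Et3N in MeCN at 80 °C, zerovalent palladium should insert only into the alkenyl C–Br bond, add 6-exo-trig to the substituted carbon of the ring alkene (making the C6–C7 bond and the quaternary C6) and leave by β-hydride elimination, giving the ethylene acetal of enone 17 F10.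
   - PPTS in wet acetone should then release 17.
   - In this variant the face of the ring alkene that is carbopalladated decides C6, so the arm selection of step 13 is no longer needed.

2. Step 13. The two diastereotopic enone arms may be discriminated poorly, or the second arm may be reduced as well. A chiral bisphosphine on copper could reinforce the substrate bias, but the fallback changes the approach to reagent-controlled desymmetrisation of the saturated ketone; it sets out from 15 and comes back at 20.
   - Exhaustive conjugate reduction of 15 with the same CuH system (2.5 equiv of silane, t-BuOH) should give (9S,10S)-10-bromo-9-(tert-butyldimethylsilyloxy)-11,11-dimethyl-7-methylidenespiro[5.5]undecan-3-one F11, in which C6 is still non-stereogenic.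
   - Deprotonation with lithium bis[(R)-1-phenylethyl]amide or its enantiomer (whichever removes the C2 proton) in the presence of Me3SiCl at −100 °C should give the trimethylsilyl analogue of 18, (6S,9S,10S)-10-bromo-9-(tert-butyldimethylsilyloxy)-11,11-dimethyl-7-methylidene-3-(trimethylsilyloxy)spiro[5.5]undec-2-ene F12.
   - NBS and then LiBr as in step 15 should give 20.

3. Step 17. The tertiary chlorosulfite may eliminate instead of collapsing, bromine may migrate through the bridged cation, or the HCl formed may add to the exocyclic alkene. The fallback replaces substitution at C3 by anti bromochlorination of a C2=C3 alkene and also bypasses step 16; it sets out from 18 and comes back at 24.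
   - MeLi should cleave the silyl enol ether 18 to the lithium enolate, which PhNTf2 traps as (6S,9S,10S)-10-bromo-9-(tert-butyldimethylsilyloxy)-11,11-dimethyl-7-methylidenespiro[5.5]undec-2-en-3-yl trifluoromethanesulfonate F13.
   - Negishi coupling (MeZnCl, Pd(PPh3)4, THF) should give (6S,9S,10S)-10-bromo-9-(tert-butyldimethylsilyloxy)-3,11,11-trimethyl-7-methylidenespiro[5.5]undec-2-ene F14.
   - Bu4NBrCl2 in CH2Cl2 at −78 °C should add bromine and chlorine anti across the more electron-rich trisubstituted alkene, chloride opening the bromonium ion at the tertiary C3; the diaxial adduct relaxes to the diequatorial chair of 24.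
   - The face on which the bromonium ion forms is the open point of this variant.

Further compounds
F1 | step 12 | 3-(4-methoxycyclohexa-1,4-dien-1-yl)-3-methylbutanoic acid | COC1=CCC(=CC1)C(C)(C)CC(=O)O
F2 | step 12 | 3-(1,4-dioxaspiro[4.5]dec-7-en-8-yl)-3-methylbutanoic acid | OC(=O)CC(C)(C)C1=CCC2(CC1)OCCO2
F3 | step 12 | 3-(1,4-dioxaspiro[4.5]dec-7-en-8-yl)-3-methylbutan-1-ol | OCCC(C)(C)C1=CCC2(CC1)OCCO2
F4 | step 12 | 3-(1,4-dioxaspiro[4.5]dec-7-en-8-yl)-3-methylbutanal | O=CCC(C)(C)C1=CCC2(CC1)OCCO2
F5 | step 12 | (2S)-2-bromo-3-(1,4-dioxaspiro[4.5]dec-7-en-8-yl)-3-methylbutanal | O=C[C@@H](Br)C(C)(C)C1=CCC2(CC1)OCCO2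
F6 | step 12 | (4RS,5S)-2,5-dibromo-6-(1,4-dioxaspiro[4.5]dec-7-en-8-yl)-6-methylhept-1-en-4-ol | C=C(Br)CC(O)[C@@H](Br)C(C)(C)C1=CCC2(CC1)OCCO2
F7 | step 12 | (5S)-2,5-dibromo-6-(1,4-dioxaspiro[4.5]dec-7-en-8-yl)-6-methylhept-1-en-4-one | C=C(Br)CC(=O)[C@@H](Br)C(C)(C)C1=CCC2(CC1)OCCO2
F8 | step 12 | (4S,5S)-2,5-dibromo-6-(1,4-dioxaspiro[4.5]dec-7-en-8-yl)-6-methylhept-1-en-4-ol | C=C(Br)C[C@H](O)[C@@H](Br)C(C)(C)C1=CCC2(CC1)OCCO2
F9 | step 12 | tert-butyldimethylsilyl ether of (4S,5S)-2,5-dibromo-6-(1,4-dioxaspiro[4.5]dec-7-en-8-yl)-6-methylhept-1-en-4-ol | C=C(Br)C[C@H](O[Si](C)(C)C(C)(C)C)[C@@H](Br)C(C)(C)C1=CCC2(CC1)OCCO2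
F10 | step 12 | ethylene acetal of enone 17 | C=C1C[C@H](O[Si](C)(C)C(C)(C)C)[C@@H](Br)C(C)(C)[C@]12CCC3(OCCO3)C=C2
F11 | step 13 | (9S,10S)-10-bromo-9-(tert-butyldimethylsilyloxy)-11,11-dimethyl-7-methylidenespiro[5.5]undecan-3-one | C=C1C[C@H](O[Si](C)(C)C(C)(C)C)[C@@H](Br)C(C)(C)C12CCC(=O)CC2
F12 | step 13 | (6S,9S,10S)-10-bromo-9-(tert-butyldimethylsilyloxy)-11,11-dimethyl-7-methylidene-3-(trimethylsilyloxy)spiro[5.5]undec-2-ene | C=C1C[C@H](O[Si](C)(C)C(C)(C)C)[C@@H](Br)C(C)(C)[C@]12CCC(O[Si](C)(C)C)=CC2
F13 | step 17 | (6S,9S,10S)-10-bromo-9-(tert-butyldimethylsilyloxy)-11,11-dimethyl-7-methylidenespiro[5.5]undec-2-en-3-yl trifluoromethanesulfonate | C=C1C[C@H](O[Si](C)(C)C(C)(C)C)[C@@H](Br)C(C)(C)[C@]12CCC(OS(=O)(=O)C(F)(F)F)=CC2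
F14 | step 17 | (6S,9S,10S)-10-bromo-9-(tert-butyldimethylsilyloxy)-3,11,11-trimethyl-7-methylidenespiro[5.5]undec-2-ene | C=C1C[C@H](O[Si](C)(C)C(C)(C)C)[C@@H](Br)C(C)(C)[C@]12CCC(C)=CC2
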